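At 6.0 h Sunday's run shows substrate, mono adduct and bis adduct, and what they leave unread I call the rest, 50.5% of the charge.

| flask | substrate | reagent | capture agent | remark | time |
|---|---|---|---|---|---|
| Tuesday's | 0.15 M (fed, over 2.5 h) | 1.8 equiv | 0.090 M | run made earlier; the fed solution adds 1.0 times the starting volume |  |
| Sunday's | 0.22 M (fed, over 2.5 h) | 1.8 equiv | 0.090 M | run made earlier; the fed solution adds 1.0 times the starting volume |  |
| flask | 0.30 M (fed, over 2.5 h) | 1.80 equiv | 0.0900 M | the fed solution adds 1.0 times the starting volume | 6.0 h |

| run | time / h | substrate / % | mono adduct / % | bis adduct / % |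
|---|---|---|---|---|
| Tuesday's | 1.00 | 26.0 | 8.8 | 3.2 |
| Tuesday's | 2.00 | 45.8 | 12.9 | 6.3 |
| Tuesday's | 3.00 | 46.6 | 16.5 | 9.0 |
| Tuesday's | 4.00 | 38.7 | 18.5 | 9.3 |
| Tuesday's | 5.00 | 35.0 | 15.3 | 10.1 |
| Tuesday's | 6.00 | 33.6 | 14.8 | 8.6 |
| Sunday's | 0.500 | 13.8 | 2.4 | 2.1 |
| Sunday's | 0.833 | 20.1 | 6.2 | 4.0 |
| Sunday's | 1.33 | 29.0 | 10.0 | 6.8 |
| Sunday's | 2.00 | 38.8 | 12.5 | 9.8 |
| Sunday's | 4.00 | 35.1 | 15.6 | 9.5 |
| Sunday's | 6.00 | 30.0 | 12.8 | 6.7 |

(standard deviation of a reading: 1 percentage point)

- charges are per starting volume, the dose included; the dosed solution carries all of it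
- a reading or a percentage of triple product counts all its forms, free or not
- percentages count the whole charge, also what has not yet gone in
- a reading of substrate is of its free form alone

- the substrate standing at 6.0 h, as a percentage of the substrate charged
- the mono adduct standing at 6.0 h, as a percentage of the substrate charged
- the bis adduct standing at 6.0 h, as a percentage of the substrate charged
- the triple product standing at 6.0 h, as a percentage of the substrate charged

So I ask how much reagent that rest holds. I suppose no reagent is left, take off one per mono adduct and two per bis adduct, and divide by the rest, which gives 3.05 reagent per substrate. I call this the mean load of the rest. But 3 is merely the middle of the scale: a rest of pure triple product reads so, and so does an equal mix of a species holding 2 and one holding 4. The load therefore can't tell them apart.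

Tuesday's run gives 3.44, higher than Sunday's, and the sum over-reads wherever reagent still stands, so Tuesday's reagent may not be through. The flask has 0.30 M of substrate, more than Sunday's 0.22 M, at the same equivalents, so I expect its reagent to be at least as far through as Sunday's, and I take Sunday's last readings for it: substrate near 30.0%, mono adduct 12.8%, bis adduct 6.7%, and a rest near 50.5%. Of that rest I book triple product as a ceiling, not as an amount.

The forecast says substrate 32%, mono adduct 14%, bis adduct 8% and triple product 46%, holding that the rest “behaves as triple product”.

The flask gives 30.7%, 13.6%, 6.76% and 6.47%, in the same order.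

    substrate + reagent → mono adduct (k = 0.00130 M⁻¹ s⁻¹)
    reagent + mono adduct → bis adduct (k = 0.00340 M⁻¹ s⁻¹)
    reagent + bis adduct → triple product (k = 0.00250 M⁻¹ s⁻¹)
    reagent + triple product → tetra adduct (k = 0.00340 M⁻¹ s⁻¹)
    reagent → decomposition product (k = 1.40 × 10⁻⁷ s⁻¹)
    bis adduct + capture agent → trapped intermediate (k = 0.00430 M⁻¹ s⁻¹)
    substrate + triple product ⇌ idle adduct, settled at all times (K = 1.20 M⁻¹)

While the feed runs, up to 2.50 h, reagent turns bis adduct into triple product and that into tetra adduct, while capture agent takes bis adduct into trapped intermediate; at the end of the feed tetra adduct stands at 16.0%, trapped intermediate at 9.36% and triple product at 5.76%. By 6.00 h the reagent, the limiting reagent here, is down to 2.15% of its charge, and the flask's load, counting that remainder, is 3.04, with tetra adduct at 22.6% and trapped intermediate at 19.6%. The same sum on the flask with 0.036 M of capture agent gives 3.34, above the 3.05 read on Sunday's run, with trapped intermediate at 8.99%.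

The readings were computed for an exercise; noise was put on by code.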